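The route rests on cutting the C4a–C5 bond of ring A in the 5,7-dihydroxyflavonol half. This ring, with OH on C5 and C7, O1 on C8a and the C4 carbonyl on C4a, is a C-acylphloroglucinol, the oxidation pattern of a folded poly-β-keto chain, and its symmetry about the C4a–C7 axis means folding can give only one ring. The key step closes it by intramolecular Claisen acylation of a linear cinnamoyl triketo ester and delivers the 2′,4′,6′-trihydroxychalcone in one operation. The precursor is a methyl (E)-9-aryl-3,5,7-trioxonon-8-enoate whose aryl group is the diaryl ether; its far ring carries a benzyl ether and a dioxolane-masked aldehyde for the second, 7-methoxy flavonol.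

Key step: step 6

Remark: the key-step product is drawn and carried as the open-chain chalcone; if part of it closes to the corresponding flavanone during work-up, this does no harm, because the following oxidative cyclisation converts both forms into the same flavone. The target has no stereocentre; the E-alkenes of the intermediates are consumed on ring closure.

Step 1
Reactants: 1 3-(benzyloxy)-4-hydroxybenzaldehyde
Product: 2 2-(benzyloxy)-4-(1,3-dioxolan-2-yl)phenol
Conditions: HOCH2CH2OH, p-TsOH (cat.), toluene, reflux with azeotropic removal of water; Et3N quench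
Reagents that add atoms: ethylene glycol, OCCO
Why: Acid-catalysed acetalisation driven by water removal masks this formyl group so that only one free aldehyde is present after the ether coupling, and the basic quench protects the acid-labile phenolic acetal.

Step 2
Reactants: 2 2-(benzyloxy)-4-(1,3-dioxolan-2-yl)phenol; 3 4-fluoro-3-methoxybenzaldehyde
Product: 4 4-[2-(benzyloxy)-4-(1,3-dioxolan-2-yl)phenoxy]-3-methoxybenzaldehyde
Conditions: K2CO3, DMF, 110 °C
Reagents that add atoms: none
Why: Nucleophilic aromatic substitution (SNAr) in which the phenoxide displaces the fluoride para to the formyl group through a stabilised Meisenheimer adduct, the dioxolane and benzyl ether being inert to carbonate.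

Step 3
Reactants: 4 4-[2-(benzyloxy)-4-(1,3-dioxolan-2-yl)phenoxy]-3-methoxybenzaldehyde
Product: 5 (E)-3-{4-[2-(benzyloxy)-4-(1,3-dioxolan-2-yl)phenoxy]-3-methoxyphenyl}-N-methoxy-N-methylprop-2-enamide
Conditions: (EtO)2P(O)CH2C(O)N(OMe)Me, NaH, THF, 0 °C → rt
Reagents that add atoms: diethyl [2-(methoxy(methyl)amino)-2-oxoethyl]phosphonate, CCOP(=O)(CC(=O)N(C)OC)OCC
Why: Horner–Wadsworth–Emmons olefination with a stabilised amide phosphonate should give the E-enamide through the reversible, thermodynamically controlled addition step and installs the N-methoxy-N-methylamide acyl donor in the same operation.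

Step 4
Reactants: 6 methyl acetoacetate
Product: 7 methyl 3,5-dioxohexanoate
Conditions: LiN(iPr)2 (2.2 equiv), THF, −78 → 0 °C; MeC(O)N(OMe)Me, −78 → 0 °C; then 1 M HCl
Reagents that add atoms: N-methoxy-N-methylacetamide, CC(=O)N(C)OC
Why: γ-Acylation of the acetoacetate dianion, whose more basic terminal carbanion adds to the N-methoxy-N-methylamide to give a chelated tetrahedral adduct that collapses to the diketone only on acidic quench, which prevents over-addition.

Step 5
Reactants: 5 (E)-3-{4-[2-(benzyloxy)-4-(1,3-dioxolan-2-yl)phenoxy]-3-methoxyphenyl}-N-methoxy-N-methylprop-2-enamide; 7 methyl 3,5-dioxohexanoate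
Product: 8 methyl (E)-9-{4-[2-(benzyloxy)-4-(1,3-dioxolan-2-yl)phenoxy]-3-methoxyphenyl}-3,5,7-trioxonon-8-enoate
Conditions: 7 (1.5 equiv), LiN(iPr)2 (3.1 equiv per 7), THF, −78 → 0 °C; then 5, −78 → −20 °C; AcOH, −78 °C; used crude
Reagents that add atoms: none
Why: Acylation of the β,δ-diketo ester trianion at its most nucleophilic terminal carbon by the N-methoxy-N-methylamide, where the hard lithium carbanion and the β-aryl group favour 1,2-attack over conjugate addition, the chelated adduct survives until the quench, and the acetal and benzyl ether are stable to amide base.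

Step 6
Reactants: 8 methyl (E)-9-{4-[2-(benzyloxy)-4-(1,3-dioxolan-2-yl)phenoxy]-3-methoxyphenyl}-3,5,7-trioxonon-8-enoate
Product: 9 (E)-3-{4-[2-(benzyloxy)-4-(1,3-dioxolan-2-yl)phenoxy]-3-methoxyphenyl}-1-(2,4,6-trihydroxyphenyl)prop-2-en-1-one
Conditions: Mg(OMe)2 (4 equiv), MeOH, rt → reflux; then cold aq. AcOH (pH 4–5), rapid extraction
Reagents that add atoms: none
Why: Mg(OMe)2 turns the chain into a chelated polyenolate in which the C6 carbanion, flanked by the C5 and C7 carbonyls, adds to the C1 ester carbonyl and the tetrahedral intermediate expels methoxide, forming the C6–C1 bond that becomes C4a–C5 of ring A. The closest known reaction type is the base-mediated Claisen (Dieckmann-type) cyclisation of 3,5,7-triketo esters to acylphloroglucinols. Ring A closes in the 6-exo-trig mode, and the cyclic triketone tautomerises at once to the aromatic phloroglucinol, which makes the closure irreversible. No stereocentre is created and the E-alkene is not touched. The selectivity needed is C-acylation over the aldol mode (C2 onto the C7 carbonyl, leading to a styryl resorcylate), over lactonisation to a pyranone and over oxa-Michael addition to the enone; it is secured by the methyl ester as a good acyl acceptor, by magnesium chelation of the C5/C7 diketone, which raises the nucleophilicity of C6 and lowers the electrophilicity of the already conjugated C7 carbonyl, and by the reversibility of the competing additions under alkoxide. Because C1, C3 and C5 end up as three equivalent ring oxygens the product is a single constitutional isomer, and the dioxolane and benzyl ether are stable to the base.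

Step 7
Reactants: 9 (E)-3-{4-[2-(benzyloxy)-4-(1,3-dioxolan-2-yl)phenoxy]-3-methoxyphenyl}-1-(2,4,6-trihydroxyphenyl)prop-2-en-1-one
Product: 12 3-(benzyloxy)-4-[4-(5,7-dihydroxy-4-oxo-4H-chromen-2-yl)-2-methoxyphenoxy]benzaldehyde, via racemic flavanone 10 (not isolated), via flavone acetal 11 (not isolated)
Conditions: I2 (10 mol%), DMSO, 120 °C; then 1 M HCl, THF, rt; Na2S2O3 wash
Reagents that add atoms: water, O
Why: Iodine-catalysed oxidative cyclisation of a 2′-hydroxychalcone in DMSO, in which oxa-Michael closure gives flavanone 10, iodine dehydrogenates it to flavone 11 while DMSO re-oxidises HI, and the aqueous acid finish hydrolyses the dioxolane to release the aldehyde for the second half.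

Step 8
Reactants: 12 3-(benzyloxy)-4-[4-(5,7-dihydroxy-4-oxo-4H-chromen-2-yl)-2-methoxyphenoxy]benzaldehyde
Product: 13 3-(benzyloxy)-4-{4-[5,7-bis(benzyloxy)-4-oxo-4H-chromen-2-yl]-2-methoxyphenoxy}benzaldehyde
Conditions: BnBr (3 equiv), K2CO3, Bu4NI (cat.), DMF, 70 °C
Reagents that add atoms: benzyl bromide, BrCc1ccccc1
Why: Williamson ether synthesis in which heating and excess reagent also alkylate the hydrogen-bonded 5-OH, so that both ring-A phenols are protected against the later oxidant while the non-enolisable aldehyde is unaffected.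

Step 9
Reactants: 14 1-(2,6-dihydroxy-4-methoxyphenyl)ethan-1-one
Product: 15 1-[2-(benzyloxy)-6-hydroxy-4-methoxyphenyl]ethan-1-one
Conditions: BnBr (1.05 equiv), K2CO3, acetone, reflux
Reagents that add atoms: benzyl bromide, BrCc1ccccc1
Why: Williamson mono-etherification of a symmetric 2,6-dihydroxyacetophenone, where the hydroxyl left after the first alkylation is hydrogen-bonded to the carbonyl and much less nucleophilic, so the reaction should stop at the monobenzyl ether.

Step 10
Reactants: 13 3-(benzyloxy)-4-{4-[5,7-bis(benzyloxy)-4-oxo-4H-chromen-2-yl]-2-methoxyphenoxy}benzaldehyde; 15 1-[2-(benzyloxy)-6-hydroxy-4-methoxyphenyl]ethan-1-one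
Product: 16 (E)-1-[2-(benzyloxy)-6-hydroxy-4-methoxyphenyl]-3-(3-(benzyloxy)-4-{4-[5,7-bis(benzyloxy)-4-oxo-4H-chromen-2-yl]-2-methoxyphenoxy}phenyl)prop-2-en-1-one
Conditions: KOH (50% aq.), EtOH/THF, 0 °C → rt; then 1 M HCl to pH 5
Reagents that add atoms: none
Why: Claisen–Schmidt condensation in which the acetophenone enolate adds to the non-enolisable aldehyde and E1cB dehydration gives the thermodynamically favoured E-enone, the 5,7-dialkoxyflavone being expected to tolerate cold ethanolic hydroxide for the time needed.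

Step 11
Reactants: 16 (E)-1-[2-(benzyloxy)-6-hydroxy-4-methoxyphenyl]-3-(3-(benzyloxy)-4-{4-[5,7-bis(benzyloxy)-4-oxo-4H-chromen-2-yl]-2-methoxyphenoxy}phenyl)prop-2-en-1-one
Product: 18 5-(benzyloxy)-2-(3-(benzyloxy)-4-{4-[5,7-bis(benzyloxy)-4-oxo-4H-chromen-2-yl]-2-methoxyphenoxy}phenyl)-7-methoxy-4H-chromen-4-one, via racemic flavanone 17 (not isolated)
Conditions: I2 (10 mol%), DMSO, 130 °C; Na2S2O3 wash
Reagents that add atoms: none
Why: The same iodine-catalysed oxidative cyclisation of a 2′-hydroxychalcone as in step 7 (oxa-Michael closure to flavanone 17, then dehydrogenation with DMSO as terminal oxidant), with the benzyl ethers expected to survive the catalytic amount of HI.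

Step 12
Reactants: 18 5-(benzyloxy)-2-(3-(benzyloxy)-4-{4-[5,7-bis(benzyloxy)-4-oxo-4H-chromen-2-yl]-2-methoxyphenoxy}phenyl)-7-methoxy-4H-chromen-4-one
Product: 20 5-(benzyloxy)-2-(3-(benzyloxy)-4-{4-[5,7-bis(benzyloxy)-3-hydroxy-4-oxo-4H-chromen-2-yl]-2-methoxyphenoxy}phenyl)-3-hydroxy-7-methoxy-4H-chromen-4-one, via bis-epoxide 19 (not isolated)
Conditions: dimethyldioxirane (DMDO, excess), acetone/CH2Cl2, 0 °C → rt; concentrate; then p-TsOH (cat.), CH2Cl2, rt
Reagents that add atoms: dimethyldioxirane, CC1(C)OO1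
Why: Electrophilic epoxidation of both flavone C2=C3 bonds by the dioxirane followed by acid-catalysed epoxide opening at C2 (cation stabilised by O1 and the aryl group) and loss of H3 gives the 3-hydroxyflavones, so the transient epoxide stereocentres are erased and need no control.

Step 13
Reactants: 20 5-(benzyloxy)-2-(3-(benzyloxy)-4-{4-[5,7-bis(benzyloxy)-3-hydroxy-4-oxo-4H-chromen-2-yl]-2-methoxyphenoxy}phenyl)-3-hydroxy-7-methoxy-4H-chromen-4-one
Product: 21 3,5-dihydroxy-2-(3-hydroxy-4-{2-methoxy-4-[3,5,7-trihydroxy-4-oxo-4H-chromen-2-yl]phenoxy}phenyl)-7-methoxy-4H-chromen-4-one (CNP0190193.0)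
Conditions: H2 (1 atm), Pd/C (10%), THF/MeOH, rt
Reagents that add atoms: none
Why: Catalytic hydrogenolysis cleaves the four benzyl aryl ethers, while the two methyl ethers, the diaryl ether and the flavonol C2=C3 enol double bonds are not reduced under these mild conditions.

Compound list
1 | 3-(benzyloxy)-4-hydroxybenzaldehyde | O=Cc1ccc(O)c(OCc2ccccc2)c1 | starting material
2 | 2-(benzyloxy)-4-(1,3-dioxolan-2-yl)phenol | Oc1ccc(C2OCCO2)cc1OCc1ccccc1 | intermediate
3 | 4-fluoro-3-methoxybenzaldehyde | COc1cc(C=O)ccc1F | starting material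
4 | 4-[2-(benzyloxy)-4-(1,3-dioxolan-2-yl)phenoxy]-3-methoxybenzaldehyde | COc1cc(C=O)ccc1Oc1ccc(C2OCCO2)cc1OCc1ccccc1 | intermediate
5 | (E)-3-{4-[2-(benzyloxy)-4-(1,3-dioxolan-2-yl)phenoxy]-3-methoxyphenyl}-N-methoxy-N-methylprop-2-enamide | CON(C)C(=O)/C=C/c1ccc(Oc2ccc(C3OCCO3)cc2OCc2ccccc2)c(OC)c1 | intermediate
6 | methyl acetoacetate (methyl 3-oxobutanoate) | COC(=O)CC(C)=O | starting material
7 | methyl 3,5-dioxohexanoate | COC(=O)CC(=O)CC(C)=O | intermediate
8 | methyl (E)-9-{4-[2-(benzyloxy)-4-(1,3-dioxolan-2-yl)phenoxy]-3-methoxyphenyl}-3,5,7-trioxonon-8-enoate (drawn as the keto form; enol tautomers expected) | COC(=O)CC(=O)CC(=O)CC(=O)/C=C/c1ccc(Oc2ccc(C3OCCO3)cc2OCc2ccccc2)c(OC)c1 | intermediate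
9 | (E)-3-{4-[2-(benzyloxy)-4-(1,3-dioxolan-2-yl)phenoxy]-3-methoxyphenyl}-1-(2,4,6-trihydroxyphenyl)prop-2-en-1-one | O=C(/C=C/c1ccc(Oc2ccc(C3OCCO3)cc2OCc2ccccc2)c(OC)c1)c1c(O)cc(O)cc1O | intermediate
10 | racemic 2-{4-[2-(benzyloxy)-4-(1,3-dioxolan-2-yl)phenoxy]-3-methoxyphenyl}-5,7-dihydroxychroman-4-one (not isolated) | O=C1CC(c2ccc(Oc3ccc(C4OCCO4)cc3OCc3ccccc3)c(OC)c2)Oc2cc(O)cc(O)c21 | intermediate
11 | 2-{4-[2-(benzyloxy)-4-(1,3-dioxolan-2-yl)phenoxy]-3-methoxyphenyl}-5,7-dihydroxy-4H-chromen-4-one (not isolated) | O=c1cc(-c2ccc(Oc3ccc(C4OCCO4)cc3OCc3ccccc3)c(OC)c2)oc2cc(O)cc(O)c12 | intermediate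
12 | 3-(benzyloxy)-4-[4-(5,7-dihydroxy-4-oxo-4H-chromen-2-yl)-2-methoxyphenoxy]benzaldehyde | O=c1cc(-c2ccc(Oc3ccc(C=O)cc3OCc3ccccc3)c(OC)c2)oc2cc(O)cc(O)c12 | intermediate
13 | 3-(benzyloxy)-4-{4-[5,7-bis(benzyloxy)-4-oxo-4H-chromen-2-yl]-2-methoxyphenoxy}benzaldehyde | O=c1cc(-c2ccc(Oc3ccc(C=O)cc3OCc3ccccc3)c(OC)c2)oc2cc(OCc3ccccc3)cc(OCc3ccccc3)c12 | intermediate
14 | 1-(2,6-dihydroxy-4-methoxyphenyl)ethan-1-one | COc1cc(O)c(C(C)=O)c(O)c1 | starting material
15 | 1-[2-(benzyloxy)-6-hydroxy-4-methoxyphenyl]ethan-1-one | COc1cc(O)c(C(C)=O)c(OCc2ccccc2)c1 | intermediate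
16 | (E)-1-[2-(benzyloxy)-6-hydroxy-4-methoxyphenyl]-3-(3-(benzyloxy)-4-{4-[5,7-bis(benzyloxy)-4-oxo-4H-chromen-2-yl]-2-methoxyphenoxy}phenyl)prop-2-en-1-one | COc1cc(O)c(C(=O)/C=C/c2ccc(Oc3ccc(-c4cc(=O)c5c(OCc6ccccc6)cc(OCc6ccccc6)cc5o4)cc3OC)c(OCc3ccccc3)c2)c(OCc2ccccc2)c1 | intermediate
17 | racemic 5-(benzyloxy)-2-(3-(benzyloxy)-4-{4-[5,7-bis(benzyloxy)-4-oxo-4H-chromen-2-yl]-2-methoxyphenoxy}phenyl)-7-methoxychroman-4-one (not isolated) | COc1cc(OCc2ccccc2)c2c(c1)OC(c1ccc(Oc3ccc(-c4cc(=O)c5c(OCc6ccccc6)cc(OCc6ccccc6)cc5o4)cc3OC)c(OCc3ccccc3)c1)CC2=O | intermediate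
18 | 5-(benzyloxy)-2-(3-(benzyloxy)-4-{4-[5,7-bis(benzyloxy)-4-oxo-4H-chromen-2-yl]-2-methoxyphenoxy}phenyl)-7-methoxy-4H-chromen-4-one | COc1cc(OCc2ccccc2)c2c(=O)cc(-c3ccc(Oc4ccc(-c5cc(=O)c6c(OCc7ccccc7)cc(OCc7ccccc7)cc6o5)cc4OC)c(OCc4ccccc4)c3)oc2c1 | intermediate
19 | bis(2,3-epoxide) of 18, each oxirane fused across C2–C3 of one chromenone (mixture of diastereomers, configuration not controlled and lost in the same step; not isolated) | COc1cc(OCc2ccccc2)c2c(c1)OC1(c3ccc(Oc4ccc(C56OC5C(=O)c5c(OCc7ccccc7)cc(OCc7ccccc7)cc5O6)cc4OC)c(OCc4ccccc4)c3)OC1C2=O | intermediate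
20 | 5-(benzyloxy)-2-(3-(benzyloxy)-4-{4-[5,7-bis(benzyloxy)-3-hydroxy-4-oxo-4H-chromen-2-yl]-2-methoxyphenoxy}phenyl)-3-hydroxy-7-methoxy-4H-chromen-4-one | COc1cc(OCc2ccccc2)c2c(=O)c(O)c(-c3ccc(Oc4ccc(-c5oc6cc(OCc7ccccc7)cc(OCc7ccccc7)c6c(=O)c5O)cc4OC)c(OCc4ccccc4)c3)oc2c1 | intermediate
21 | 3,5-dihydroxy-2-(3-hydroxy-4-{2-methoxy-4-[3,5,7-trihydroxy-4-oxo-4H-chromen-2-yl]phenoxy}phenyl)-7-methoxy-4H-chromen-4-one (CNP0190193.0) | COc1cc(O)c2c(=O)c(O)c(-c3ccc(Oc4ccc(-c5oc6cc(O)cc(O)c6c(=O)c5O)cc4OC)c(O)c3)oc2c1 | target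

Total step count: 13. Longest linear sequence: 11 steps (1, 2, 3, 5, 6, 7, 8, 10, 11, 12, 13); steps 4 and 9 are one-step side branches.

Steps most likely to fail

Step 6. The chain may fold in the aldol sense (C2 onto the C7 carbonyl) and aromatise to a styryl resorcylate, lactonise through an enol oxygen to a pyranone, or close by oxa-Michael addition to the enone instead of undergoing C-acylation. The fallback builds ring A in the conventional way from a preformed phloroglucinol; it sets out from aldehyde 4 and comes back to the route at 13. Commercial 2′,4′,6′-trihydroxyacetophenone is dibenzylated (BnBr, K2CO3, acetone, reflux) to 1-[2,4-bis(benzyloxy)-6-hydroxyphenyl]ethan-1-one F1. Claisen–Schmidt condensation of F1 with 4 (KOH, EtOH/THF, rt) should give (E)-1-[2,4-bis(benzyloxy)-6-hydroxyphenyl]-3-{4-[2-(benzyloxy)-4-(1,3-dioxolan-2-yl)phenoxy]-3-methoxyphenyl}prop-2-en-1-one F2. Iodine-catalysed oxidative cyclisation (I2, DMSO, 130 °C) converts it into 5,7-bis(benzyloxy)-2-{4-[2-(benzyloxy)-4-(1,3-dioxolan-2-yl)phenoxy]-3-methoxyphenyl}-4H-chromen-4-one F3, and 1 M HCl in THF then removes the dioxolane to give 13.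

Step 5. The polyanion may add in the conjugate sense to the cinnamoyl acceptor, may be quenched by proton transfer before acylation, or the sensitive triketo ester may cyclise during work-up. The fallback carries the chain in dioxinone-masked form; it sets out from amide 5 and comes back at 8. Commercial 2,2,6-trimethyl-4H-1,3-dioxin-4-one is acetylated through its lithium dienolate (LiN(SiMe3)2, THF, −78 °C, then acetyl chloride) to 2,2-dimethyl-6-(2-oxopropyl)-4H-1,3-dioxin-4-one F4. The dianion of F4 (LiN(iPr)2, 2 equiv, THF, −78 °C) is acylated at its terminal methyl group by 5 to give 6-[(E)-6-{4-[2-(benzyloxy)-4-(1,3-dioxolan-2-yl)phenoxy]-3-methoxyphenyl}-2,4-dioxohex-5-en-1-yl]-2,2-dimethyl-4H-1,3-dioxin-4-one F5. Thermolysis of F5 in toluene containing methanol at 110 °C (loss of acetone and methanolysis) should give triketo ester 8, which is taken directly into step 6.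

Step 12. Oxidation may be incomplete at one of the two flavone units, or may go too far through attack on benzylic C–H bonds or the electron-rich rings. The fallback replaces epoxidation by deprotonation, borylation and oxidation; it sets out from 18 and comes back at 20. Both C3–H positions are lithiated with LiN(iPr)2 in THF at −78 °C, the dianion is trapped with B(OMe)3 to give the 3,3″-bis(dimethoxyboryl) derivative of 18 F6, and oxidation of the crude boronate with H2O2/AcOH turns each C–B bond into C–OH to give 20.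

Further compounds
F1 | step 6 | 1-[2,4-bis(benzyloxy)-6-hydroxyphenyl]ethan-1-one | CC(=O)c1c(O)cc(OCc2ccccc2)cc1OCc1ccccc1
F2 | step 6 | (E)-1-[2,4-bis(benzyloxy)-6-hydroxyphenyl]-3-{4-[2-(benzyloxy)-4-(1,3-dioxolan-2-yl)phenoxy]-3-methoxyphenyl}prop-2-en-1-one | O=C(/C=C/c1ccc(Oc2ccc(C3OCCO3)cc2OCc2ccccc2)c(OC)c1)c1c(O)cc(OCc2ccccc2)cc1OCc1ccccc1
F3 | step 6 | 5,7-bis(benzyloxy)-2-{4-[2-(benzyloxy)-4-(1,3-dioxolan-2-yl)phenoxy]-3-methoxyphenyl}-4H-chromen-4-one | O=c1cc(-c2ccc(Oc3ccc(C4OCCO4)cc3OCc3ccccc3)c(OC)c2)oc2cc(OCc3ccccc3)cc(OCc3ccccc3)c12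
F4 | step 5 | 2,2-dimethyl-6-(2-oxopropyl)-4H-1,3-dioxin-4-one | CC(=O)CC1=CC(=O)OC(C)(C)O1
F5 | step 5 | 6-[(E)-6-{4-[2-(benzyloxy)-4-(1,3-dioxolan-2-yl)phenoxy]-3-methoxyphenyl}-2,4-dioxohex-5-en-1-yl]-2,2-dimethyl-4H-1,3-dioxin-4-one | CC1(C)OC(=O)C=C(CC(=O)CC(=O)/C=C/c2ccc(Oc3ccc(C4OCCO4)cc3OCc3ccccc3)c(OC)c2)O1
F6 | step 12 | 3,3″-bis(dimethoxyboryl) derivative of 18 (a B(OMe)2 group on C3 of each chromenone) | COc1cc(OCc2ccccc2)c2c(=O)c(B(OC)OC)c(-c3ccc(Oc4ccc(-c5oc6cc(OCc7ccccc7)cc(OCc7ccccc7)c6c(=O)c5B(OC)OC)cc4OC)c(OCc4ccccc4)c3)oc2c1
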